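**Retrosynthetic overview**

1. Target ⇒ intramolecular hetero-Diels–Alder reaction (carbocycle C3–C4 bond and O–CMe2 bond of ring A) ⇒ 3-alkylidenequinoline-2,4-dione ⇒ [2+2]/ring opening between an aldehyde C=O and 1-methyl-3,4-didehydroquinolin-2-one, which makes the ring-A O–C4(quinolone A) and C3(quinolone A)–C3 bonds together. Carbocycle in p-menthane numbering: C1 = C(Me)–O, C3 = CH on quinolone A, C4 = CH–CMe2, C5 = CH on quinolone B.
2. Feature that makes this possible: ring B of the aldehyde, the dihydropyran O1–C2–C3–C4 fused to quinolone B, holds CH2–CH=O (on C2) and CH=CMe2 (on C4) on the same face. The C=O supplies the ring-A oxygen and C3; the alkene supplies C4 and CMe2.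
3. Aldehyde ⇒ oxa-Michael closure of ring B from a 5-quinolinyl citral ⇒ nitrile reduction ⇒ Horner–Wadsworth–Emmons olefination of a methyl ketone ⇒ catalytic enantioselective Michael addition of 4-hydroxy-1-methylquinolin-2-one to 6-methylhepta-3,5-dien-2-one (sets C5, the one controlling centre).
4. Hetaryne precursor (3-silyl 4-triflate) ⇒ bromination, then silylation/retro-Brook/triflation of the same quinolinone.
5. Ring order: both quinolone bicycles are bought; ring B is closed next; then, in one operation, the transient oxete, ring A and the carbocycle.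

Key step: step 6

Assumption: the (S,S)-diamine of step 1 is taken to give the S adduct, by analogy with the warfarin series; if the sense is the opposite, the (R,R)-diamine is used.

**Route**

Step 1
Reactants: 1 4-hydroxy-1-methylquinolin-2(1H)-one; 2 (3E)-6-methylhepta-3,5-dien-2-one
Product: 3 4-hydroxy-1-methyl-3-[(4S)-2-methyl-6-oxohept-2-en-4-yl]quinolin-2(1H)-one (in equilibrium with its cyclic hemiketals)
Conditions: (S,S)-1,2-diphenylethane-1,2-diamine (10 mol%), AcOH (10 equiv), THF, 23 °C
Reagents that add atoms: none
Why: Primary-amine (iminium) catalysed enantioselective Michael addition of the warfarin type should deliver the enol carbon C3 of 1 to the β-carbon of 2 (the δ-carbon is blocked by its two methyl groups), the diamine fixing the new stereocentre as S by hydrogen-bond-directed attack on one face of the iminium ion.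

Step 2
Reactants: 3 4-hydroxy-1-methyl-3-[(4S)-2-methyl-6-oxohept-2-en-4-yl]quinolin-2(1H)-one
Product: 4 (5S)-5-(4-hydroxy-1-methyl-2-oxo-1,2-dihydroquinolin-3-yl)-3,7-dimethylocta-2,6-dienenitrile (2E/2Z mixture)
Conditions: (EtO)2P(O)CH2CN (2 equiv), NaH (3.2 equiv), THF, 0 → 60 °C; aq. NH4Cl
Reagents that add atoms: diethyl (cyanomethyl)phosphonate, N#CCP(=O)(OCC)OCC
Why: Horner–Wadsworth–Emmons olefination of the methyl ketone, run on the sodium 4-oxide so that the hemiketal is open and retro-Michael loss of a dianion is disfavoured, should give the β-methyl unsaturated nitrile as an E/Z mixture whose geometry is erased in step 3, without touching the stereocentre.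

Step 3
Reactants: 4 (5S)-5-(4-hydroxy-1-methyl-2-oxo-1,2-dihydroquinolin-3-yl)-3,7-dimethylocta-2,6-dienenitrile
Product: 7 cis-aldehyde 2-[(2R,4S)-2,6-dimethyl-4-(2-methylprop-1-en-1-yl)-5-oxo-3,4,5,6-tetrahydro-2H-pyrano[3,2-c]quinolin-2-yl]acetaldehyde, via enal 5 (not isolated), via epimer mixture 6 (not isolated)
Conditions: i-Bu2AlH (3 equiv), CH2Cl2, −78 °C; aq. potassium sodium tartrate, then 1 M HCl; DBU (0.2 equiv), CH2Cl2, 23 °C; SiO2 separation, 2S epimer and residual enal returned to DBU
Reagents that add atoms: water, O
Why: Partial reduction of the nitrile with i-Bu2AlH and hydrolysis of the aldimine should give the citral-type enal 5, which closes ring B by base-catalysed 6-exo-trig oxa-Michael addition of the 4-OH to the β-carbon (this also removes the enal unsaturation, so that the later quinone methide cannot escape to a 2H-pyran); the new quaternary centre C2 is not controlled, both epimers forming reversibly through E1cB opening, so the 2R epimer with CH2CHO and alkenyl syn is separated and the 2S epimer is re-equilibrated.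

Step 4
Reactants: 1 4-hydroxy-1-methylquinolin-2(1H)-one
Product: 8 3-bromo-4-hydroxy-1-methylquinolin-2(1H)-one
Conditions: NBS (1.05 equiv), MeCN, 23 °C
Reagents that add atoms: N-bromosuccinimide, O=C1CCC(=O)N1Br
Why: Electrophilic bromination of the enol carbon C3 of the vinylogous acid places the halogen needed for the silyl migration of step 5.

Step 5
Reactants: 8 3-bromo-4-hydroxy-1-methylquinolin-2(1H)-one
Product: 11 1-methyl-2-oxo-3-(trimethylsilyl)-1,2-dihydroquinolin-4-yl trifluoromethanesulfonate, via silyl ether 9 (not isolated), via lithium oxide 10 (not isolated)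
Conditions: (Me3Si)2NH, THF, 65 °C, then evaporation; n-BuLi (1.1 equiv), THF, −100 → −78 °C; Tf2O (1.2 equiv), −78 → 0 °C
Reagents that add atoms: hexamethyldisilazane, C[Si](C)(C)N[Si](C)(C)C; trifluoromethanesulfonic anhydride, O=S(=O)(OS(=O)(=O)C(F)(F)F)C(F)(F)F
Why: The standard one-flask route to ortho-silylaryl triflates is applied: O-silylation, bromine–lithium exchange with anionic 1,3 O-to-C silyl migration (retro-Brook rearrangement) and O-triflation of the resulting lithium oxide, which is never protonated so that the C–Si bond should survive.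

Step 6
Reactants: 7 cis-aldehyde 2-[(2R,4S)-2,6-dimethyl-4-(2-methylprop-1-en-1-yl)-5-oxo-3,4,5,6-tetrahydro-2H-pyrano[3,2-c]quinolin-2-yl]acetaldehyde; 11 1-methyl-2-oxo-3-(trimethylsilyl)-1,2-dihydroquinolin-4-yl trifluoromethanesulfonate
Product: 15 target bis-quinolinone (1R,3S,4R,5S in the p-menthane numbering of the carbocycle), via hetaryne 12 (not isolated), via oxete 13 (not isolated), via quinone methide 14 (not isolated)
Conditions: 11 (1.6 equiv, added over 4 h), [Bu4N][Ph3SiF2] (2 equiv), toluene–THF, 23 °C, then 80 °C
Reagents that add atoms: none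
Why: Proposed new method: fluoride strips the C3 silyl group of 11 and triflate leaves from C4 to give the strained 3,4-didehydroquinolinone 12, whose C4 (β to the lactam carbonyl and distal to its inductive pull) should take the aldehyde oxygen of 7 while the incipient C3 anion closes on the carbonyl carbon in a formal [2+2], so that the O–C4 and C3–C bonds of ring A are made together; the closest known reaction type is the insertion of silylaryl-triflate-derived arynes into the C=O bond of aldehydes and formamides to give benzoxetes and ortho-quinone methides that are trapped in [4+2] reactions, here extended to a pyridone-type hetaryne and an intramolecular trap. The oxete 13 (four-membered ring closed by the [2+2]) should open by 4π-electrocyclic cleavage to the 3-alkylidenequinoline-2,4-dione 14, a 1-oxadiene of the kind formed in domino Knoevenagel/hetero-Diels–Alder reactions of 4-hydroxyquinolinones. Intramolecular inverse-demand hetero-Diels–Alder reaction of 14 with the 2-methylprop-1-enyl group then closes the dihydropyran ring A (concerted [4+2], O–CMe2 and C3–C4 bonds) and, as its tether ring, the cyclohexane (type 1 intramolecular mode, six-membered chair). The two new stereocentres (the former aldehyde carbon and the former alkene CH) are set by ring B: its 2S and 4S centres hold the two reacting arms syn and axial, so the carbocycle can only form on one face as the chair of a 2-oxabicyclo[3.3.1]nonane, and the exo-E-anti chair transition state puts both the C3–quinolone and the C4–CMe2 bonds equatorial, which gives the trans ring fusion with H-4 syn to H-5. The step needs O-to-C4 regioselectivity in the capture of 12 (secured by the polarisation of the hetaryne), capture by the aldehyde in preference to an ene reaction with the alkene (secured by slow release of 12 into an excess of carbonyl groups) and integrity of the β-aryloxy aldehyde (secured by the weakly basic silicate as fluoride source). The cycloaddition is reversible on heating, so a kinetically formed cis-fused adduct should drain into the trans-fused product with both ring-A bonds equatorial.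

**Compound list**

1 | 4-hydroxy-1-methylquinolin-2(1H)-one | Cn1c(=O)cc(O)c2ccccc12 | starting material
2 | (3E)-6-methylhepta-3,5-dien-2-one | CC(=O)/C=C/C=C(C)C | starting material
3 | 4-hydroxy-1-methyl-3-[(4S)-2-methyl-6-oxohept-2-en-4-yl]quinolin-2(1H)-one (open form) | CC(=O)C[C@@H](C=C(C)C)c1c(O)c2ccccc2n(C)c1=O | intermediate
4 | (5S)-5-(4-hydroxy-1-methyl-2-oxo-1,2-dihydroquinolin-3-yl)-3,7-dimethylocta-2,6-dienenitrile (2E/2Z mixture) | N#CC=C(C)C[C@@H](C=C(C)C)c1c(O)c2ccccc2n(C)c1=O | intermediate
5 | (5S)-5-(4-hydroxy-1-methyl-2-oxo-1,2-dihydroquinolin-3-yl)-3,7-dimethylocta-2,6-dienal (2E/2Z mixture) | O=CC=C(C)C[C@@H](C=C(C)C)c1c(O)c2ccccc2n(C)c1=O | intermediate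
6 | 2-[(4S)-2,6-dimethyl-4-(2-methylprop-1-en-1-yl)-5-oxo-3,4,5,6-tetrahydro-2H-pyrano[3,2-c]quinolin-2-yl]acetaldehyde, both C2 epimers | O=CCC1(C)C[C@@H](C=C(C)C)c2c(O1)c1ccccc1n(C)c2=O | intermediate
7 | 2-[(2R,4S)-2,6-dimethyl-4-(2-methylprop-1-en-1-yl)-5-oxo-3,4,5,6-tetrahydro-2H-pyrano[3,2-c]quinolin-2-yl]acetaldehyde (CH2CHO and alkenyl syn) | O=CC[C@@]1(C)C[C@@H](C=C(C)C)c2c(O1)c1ccccc1n(C)c2=O | intermediate
8 | 3-bromo-4-hydroxy-1-methylquinolin-2(1H)-one | Cn1c(=O)c(Br)c(O)c2ccccc12 | intermediate
9 | 3-bromo-1-methyl-4-[(trimethylsilyl)oxy]quinolin-2(1H)-one | Cn1c(=O)c(Br)c(O[Si](C)(C)C)c2ccccc12 | intermediate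
10 | lithium 1-methyl-2-oxo-3-(trimethylsilyl)-1,2-dihydroquinolin-4-olate | Cn1c(=O)c([Si](C)(C)C)c([O-])c2ccccc12.[Li+] | intermediate
11 | 1-methyl-2-oxo-3-(trimethylsilyl)-1,2-dihydroquinolin-4-yl trifluoromethanesulfonate | Cn1c(=O)c([Si](C)(C)C)c(OS(=O)(=O)C(F)(F)F)c2ccccc12 | intermediate
12 | 1-methyl-3,4-didehydroquinolin-2(1H)-one (hetaryne) | CN1C(=O)C#Cc2ccccc12 | intermediate
13 | oxete: [2+2] adduct of 12 across the C=O of 7 (O on C4, CH on C3 of quinolone A; oxete CH of either configuration) | CN1C(=O)C2=C(OC2C[C@@]3(C)C[C@@H](C=C(C)C)c4c(O3)c3ccccc3n(C)c4=O)c2ccccc12 | intermediate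
14 | quinone methide: 1-methyl-3-alkylidenequinoline-2,4(1H,3H)-dione carrying the ring-B unit of 7 on the alkylidene CH2 | CN1C(=O)C(=CC[C@@]2(C)C[C@@H](C=C(C)C)c3c(O2)c2ccccc2n(C)c3=O)C(=O)c2ccccc12 | intermediate
15 | target bis-quinolinone: carbocycle 1R,3S,4R,5S (p-menthane numbering); ring A trans-fused (H-3 anti to H-4), H-4 syn to H-5, ether bridge O–C1 syn to the C5–quinolone bond | Cn1c(=O)c2c(c3ccccc31)OC(C)(C)[C@@H]1[C@@H]2C[C@@]2(C)C[C@@H]1c1c(c3ccccc3n(C)c1=O)O2 | target

**Step count and risks**

Total step count: 6. Longest linear sequence: 4 (steps 1, 2, 3, 6).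

Steps most likely to fail:

1. Step 6. The hetaryne may not be generated or captured cleanly: direct displacement of triflate at C4, protodesilylation, an ene reaction with the trisubstituted alkene, or fluoride-induced E1cB opening of ring B could each divert the sequence. The fallback is the known domino Knoevenagel/intramolecular hetero-Diels–Alder reaction. It sets out from 7 (or from the epimer mixture 6, because the amine salt also equilibrates C2 and only the syn series can cyclise) and 1, with ethylenediammonium diacetate (10 mol%) in MeCN or toluene at 25–80 °C. Condensation should give the same quinone methide 14, where the fallback rejoins the route, and from there 15. It makes no compound outside the list (F0).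

2. Step 5. n-BuLi may attack the lactam carbonyl, the O-to-C silyl migration may be incomplete, or the C-silyl oxide may lose silicon before triflation. The fallback sets out from 1 and installs silicon by carbamate-directed lithiation. Isopropyl isocyanate and Et3N should give 1-methyl-2-oxo-1,2-dihydroquinolin-4-yl N-(propan-2-yl)carbamate F1. Transient N-silylation (Me3SiOTf, TMEDA), n-BuLi/TMEDA at −78 °C and Me3SiCl should give the 3-trimethylsilyl carbamate F2. Carbamate cleavage with DBU/Et2NH in MeCN followed by PhNTf2 in the same flask rejoins the route at 11.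

3. Step 3. The oxa-Michael equilibrium may lie on the open side or give little of the 2R epimer, ring B may reopen on silica, and the nitrile may be over-reduced. The fallback sets out from 3 and closes ring B as an ether that cannot reopen, with C2 under ligand control. CH2=CHMgBr/CeCl3 should give the tertiary allylic alcohol 4-hydroxy-3-[(4S)-6-hydroxy-2,6-dimethylocta-2,7-dien-4-yl]-1-methylquinolin-2(1H)-one F3. LiN(SiMe3)2 and ClCO2Me should give its bis(methyl carbonate) F4. Asymmetric allylic etherification with Pd2(dba)3·CHCl3 and the enantiomer of the Trost diaminocyclohexane bis(2-diphenylphosphinobenzamide) ligand that delivers 2R should give (2R,4S)-2-ethenyl-2,6-dimethyl-4-(2-methylprop-1-en-1-yl)-2,3,4,6-tetrahydro-5H-pyrano[3,2-c]quinolin-5-one F5. Hydroboration of the vinyl group with 9-BBN and oxidation with NaBO3·4H2O should give the primary alcohol (2R,4S)-2-(2-hydroxyethyl)-2,6-dimethyl-4-(2-methylprop-1-en-1-yl)-2,3,4,6-tetrahydro-5H-pyrano[3,2-c]quinolin-5-one F6. Dess–Martin oxidation rejoins the route at 7, which is used at once.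

**Further compounds**

F0 | step 6 | none | none
F1 | step 5 | 1-methyl-2-oxo-1,2-dihydroquinolin-4-yl N-(propan-2-yl)carbamate | CC(C)NC(=O)Oc1cc(=O)n(C)c2ccccc12
F2 | step 5 | 1-methyl-2-oxo-3-(trimethylsilyl)-1,2-dihydroquinolin-4-yl N-(propan-2-yl)carbamate | CC(C)NC(=O)Oc1c([Si](C)(C)C)c(=O)n(C)c2ccccc12
F3 | step 3 | 4-hydroxy-3-[(4S)-6-hydroxy-2,6-dimethylocta-2,7-dien-4-yl]-1-methylquinolin-2(1H)-one (both C6 epimers) | C=CC(C)(O)C[C@@H](C=C(C)C)c1c(O)c2ccccc2n(C)c1=O
F4 | step 3 | bis(methyl carbonate) of F3 (tertiary allylic O and quinolone 4-O) | C=CC(C)(OC(=O)OC)C[C@@H](C=C(C)C)c1c(OC(=O)OC)c2ccccc2n(C)c1=O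
F5 | step 3 | (2R,4S)-2-ethenyl-2,6-dimethyl-4-(2-methylprop-1-en-1-yl)-2,3,4,6-tetrahydro-5H-pyrano[3,2-c]quinolin-5-one | C=C[C@@]1(C)C[C@@H](C=C(C)C)c2c(O1)c1ccccc1n(C)c2=O
F6 | step 3 | (2R,4S)-2-(2-hydroxyethyl)-2,6-dimethyl-4-(2-methylprop-1-en-1-yl)-2,3,4,6-tetrahydro-5H-pyrano[3,2-c]quinolin-5-one | OCC[C@@]1(C)C[C@@H](C=C(C)C)c2c(O1)c1ccccc1n(C)c2=O
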